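## Retrosynthetic overview

1. Target 21 ⇒ acetylation of hydroxy lactone 20 ⇒ bis-enal 17 by the key C–O events: α-face syn-dihydroxylation of C8=C9, closure of the new 8-OH onto one of two identical acrolein arms, and oxidation of that lactol to the lactone.
2. 17 ⇒ double allylic C–H oxidation and C6–O angeloylation of cyclohexenol 12 ⇒ face-selective reduction of ketone 11.
3. 11 ⇒ acyl–ene closure of the C6–C7 bond in open-chain (Z)-diene acid 9 ⇒ enyne acid 8 (the alkyne is a masked cis-alkene for the later diol).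
4. 8 ⇒ enantioselective Ireland–Claisen rearrangement (C5–C10 bond) of ester 5 ⇒ enynol 3 (Sonogashira of 1 + 2) and acid 4.
5. Ring order: cyclohexene (step 5), then γ-lactone (step 9).

Assumption: elemane numbering is used for locants and α/β (C10 carries Me and the C1=C2 vinyl, C5 the C3=C4–C15 arm, C7 the C11(=C13)–C12 arm); the (R,R)-diazaborolidine is taken to give acid 8 as drawn, otherwise its (S,S)-antipode is used.

## Route

Step 1
Reactants: 1 (2E)-3-methylpent-2-en-4-yn-1-ol; 2 1-bromo-2-methylprop-1-ene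
Product: 3 (2E)-3,7-dimethylocta-2,6-dien-4-yn-1-ol
Conditions: PdCl2(PPh3)2 (2 mol %), CuI (4 mol %), Et3N, THF, rt
Reagents that add atoms: none
Why: Sonogashira coupling of a terminal alkyne with a vinyl bromide; the free allylic alcohol is tolerated and the 2E geometry is untouched.

Step 2
Reactants: 3 (2E)-3,7-dimethylocta-2,6-dien-4-yn-1-ol; 4 3-methylbut-3-enoic acid
Product: 5 (2E)-3,7-dimethylocta-2,6-dien-4-yn-1-yl 3-methylbut-3-enoate
Conditions: DCC, DMAP (5 mol %), CH2Cl2, 0 °C
Reagents that add atoms: none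
Why: Steglich esterification; low temperature and little DMAP keep the β,γ-double bond out of conjugation.

Step 3
Reactants: 5 (2E)-3,7-dimethylocta-2,6-dien-4-yn-1-yl 3-methylbut-3-enoate
Product: 8 (2S,3S)-3-ethenyl-3,7-dimethyl-2-(prop-1-en-2-yl)oct-6-en-4-ynoic acid, via boron ketene acetal 6 (not isolated), via acyloxyborane 7 (not isolated)
Conditions: (R,R)-bis-sulfonamide (1.2 equiv), BBr3, CH2Cl2, rt, evaporate; then 5, Et3N, toluene–hexane, −78 °C, then −20 → 4 °C; H2O work-up
Reagents that add atoms: none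
Why: Enantioselective boron-enolate Ireland–Claisen rearrangement, in which the E(O)-enolate and the 2E-alkene react through a chair with the isopropenyl and the C10 methyl both axial (giving Me cis to isopropenyl and vinyl trans at C5/C10) while the chiral diazaborolidine chooses the enolate face and so sets both centres absolutely.

Step 4
Reactants: 8 (2S,3S)-3-ethenyl-3,7-dimethyl-2-(prop-1-en-2-yl)oct-6-en-4-ynoic acid
Product: 9 (2S,3R,4Z)-3-ethenyl-3,7-dimethyl-2-(prop-1-en-2-yl)octa-4,6-dienoic acid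
Conditions: Zn(Cu/Ag), MeOH–H2O (1:1), 45 °C
Reagents that add atoms: none
Why: Activated-zinc (Boland-type) semi-reduction, which is selective for conjugated enynes, gives the 4Z-diene and leaves the vinyl and isopropenyl groups alone.

Step 5
Reactants: 9 (2S,3R,4Z)-3-ethenyl-3,7-dimethyl-2-(prop-1-en-2-yl)octa-4,6-dienoic acid
Product: 11 (2S,3R,6S)-3-ethenyl-3-methyl-2,6-di(prop-1-en-2-yl)cyclohex-4-en-1-one, via acid chloride 10 (not isolated)
Conditions: 1-chloro-N,N,2-trimethylprop-1-en-1-amine (Ghosez reagent), CH2Cl2, 0 °C; then Me2AlCl (2.2 equiv), CH2Cl2, −78 → −20 °C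
Reagents that add atoms: none
Why: Lewis-acid acyl–ene (Friedel–Crafts-type) cyclisation in which the acylium attacks C7 of the isobutenyl unit through a chair-like six-membered transition state and a methyl hydrogen is lost to give the isopropenyl group, the new C7 substituent ending pseudo-equatorial and cis to the C5 isopropenyl, while Me2AlCl removes HCl as methane so the β,γ-enone does not conjugate.

Step 6
Reactants: 11 (2S,3R,6S)-3-ethenyl-3-methyl-2,6-di(prop-1-en-2-yl)cyclohex-4-en-1-one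
Product: 12 (1R,2S,3R,6S)-3-ethenyl-3-methyl-2,6-di(prop-1-en-2-yl)cyclohex-4-en-1-ol
Conditions: L-Selectride, THF, −78 °C; H2O quench
Reagents that add atoms: none
Why: Bulky-hydride ketone reduction; the pseudo-axial C10 methyl blocks the β face, so hydride enters from the α face and gives the axial 6β-alcohol, cis to both isopropenyl groups.

Step 7
Reactants: 12 (1R,2S,3R,6S)-3-ethenyl-3-methyl-2,6-di(prop-1-en-2-yl)cyclohex-4-en-1-ol; 13 angelic acid, (2Z)-2-methylbut-2-enoic acid
Product: 15 (1R,2S,3R,6S)-3-ethenyl-3-methyl-2,6-di(prop-1-en-2-yl)cyclohex-4-en-1-yl (2Z)-2-methylbut-2-enoate, via mixed anhydride 14 (not isolated)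
Conditions: 13, 2,4,6-trichlorobenzoyl chloride, Et3N, toluene, rt; then 12, toluene, 80 °C
Reagents that add atoms: none
Why: Yamaguchi-type mixed-anhydride esterification, the usual way to put an angelate on a hindered secondary alcohol without Z→E isomerisation; C6 keeps its configuration.

Step 8
Reactants: 15 (1R,2S,3R,6S)-3-ethenyl-3-methyl-2,6-di(prop-1-en-2-yl)cyclohex-4-en-1-yl (2Z)-2-methylbut-2-enoate
Product: 17 6β-angeloyloxy-elema-1,3,8,11(13)-tetraene-12,15-dial (both prop-1-en-2-yl groups now 3-oxoprop-1-en-2-yl), via diol 16 (not isolated)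
Conditions: SeO2 (0.5 equiv), t-BuOOH (4 equiv), CH2Cl2, rt; then filter, MnO2, CH2Cl2, rt
Reagents that add atoms: tert-butyl hydroperoxide CC(C)(C)OO; selenium dioxide O=[Se]=O
Why: SeO2/t-BuOOH allylic oxidation (ene reaction then [2,3]-shift) goes at the CH3 of each 1,1-disubstituted alkene in preference to the methines, and MnO2 takes the allylic alcohols on to the two 2-substituted acroleins without touching a stereocentre.

Step 9
Reactants: 17 6β-angeloyloxy-elema-1,3,8,11(13)-tetraene-12,15-dial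
Product: 20 6β-angeloyloxy-9α-hydroxy-elema-1,3,11(13)-trien-15-al-12,8α-olide, via diol 18 (not isolated), via lactol 19 (not isolated)
Conditions: OsO4 (2 mol %), NMO (1.2 equiv), acetone–H2O (10:1), 0 °C → rt; then MeCN, [Cu(MeCN)4]OTf/2,2'-bipyridine/TEMPO (5 mol % each), N-methylimidazole (10 mol %), air, rt
Reagents that add atoms: N-methylmorpholine N-oxide C[N+]1([O-])CCOCC1; water O (both oxygens are delivered through catalytic OsO4, O=[Os](=O)(=O)=O)
Why: Proposed new method: a one-flask dihydroxylative lactonisation in which OsO4 adds to the only electron-rich alkene (C8=C9) from the α face, anti to the pseudo-axial C10 methyl and the axial C6 ester, to set C8 and C9, the new 8α-OH then closes 5-exo onto the only formyl group within reach (C12) to give the trans-fused γ-lactol, and Cu/TEMPO/O2, which oxidises hemiacetal and primary C–H but not hindered secondary alcohols or free enals, turns that lactol into the lactone, so C–O bond formation also tells the two identical acrolein arms apart; the closest known reactions are the Upjohn dihydroxylation and the Cu/nitroxyl aerobic oxidative lactonisation of 1,4-diols, which have not been merged or applied to a hydroxy-dialdehyde.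

Step 10
Reactants: 20 6β-angeloyloxy-9α-hydroxy-elema-1,3,11(13)-trien-15-al-12,8α-olide
Product: 21 CNP0228039.1, 9α-acetoxy-6β-angeloyloxy-elema-1,3,11(13)-trien-15-al-12,8α-olide
Conditions: Ac2O, DMAP (cat.), pyridine, CH2Cl2, 0 °C → rt
Reagents that add atoms: acetic anhydride CC(=O)OC(C)=O
Why: DMAP-catalysed acetylation of the remaining axial 9α-alcohol, with retention at C9.

## Compound list

1 | (2E)-3-methylpent-2-en-4-yn-1-ol | OC/C=C(\C)C#C | starting material
2 | 1-bromo-2-methylprop-1-ene | BrC=C(C)C | starting material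
3 | (2E)-3,7-dimethylocta-2,6-dien-4-yn-1-ol | OC/C=C(\C)C#CC=C(C)C | intermediate
4 | 3-methylbut-3-enoic acid | C=C(C)CC(=O)O | starting material
5 | (2E)-3,7-dimethylocta-2,6-dien-4-yn-1-yl 3-methylbut-3-enoate | C=C(C)CC(=O)OC/C=C(\C)C#CC=C(C)C | intermediate
6 | boron ketene acetal of 5 (O–B trans to the isopropenyl group; B is the (4R,5R)-1,3-bis{[3,5-bis(trifluoromethyl)phenyl]sulfonyl}-4,5-diphenyl-1,3,2-diazaborolidin-2-yl group) | C=C(C)/C=C(/OB1N(S(=O)(=O)c2cc(C(F)(F)F)cc(C(F)(F)F)c2)[C@H](c2ccccc2)[C@@H](c2ccccc2)N1S(=O)(=O)c1cc(C(F)(F)F)cc(C(F)(F)F)c1)OC/C=C(\C)C#CC=C(C)C | intermediate (not isolated)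
7 | acyloxyborane of acid 8 (same diazaborolidinyl group on the carboxylate oxygen) | C=C[C@](C)(C#CC=C(C)C)[C@H](C(C)=C)C(=O)OB1N(S(=O)(=O)c2cc(C(F)(F)F)cc(C(F)(F)F)c2)[C@H](c2ccccc2)[C@@H](c2ccccc2)N1S(=O)(=O)c1cc(C(F)(F)F)cc(C(F)(F)F)c1 | intermediate (not isolated)
8 | (2S,3S)-3-ethenyl-3,7-dimethyl-2-(prop-1-en-2-yl)oct-6-en-4-ynoic acid | C=C[C@](C)(C#CC=C(C)C)[C@H](C(C)=C)C(=O)O | intermediate
9 | (2S,3R,4Z)-3-ethenyl-3,7-dimethyl-2-(prop-1-en-2-yl)octa-4,6-dienoic acid | C=C[C@](C)(/C=C\C=C(C)C)[C@H](C(C)=C)C(=O)O | intermediate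
10 | (2S,3R,4Z)-3-ethenyl-3,7-dimethyl-2-(prop-1-en-2-yl)octa-4,6-dienoyl chloride | C=C[C@](C)(/C=C\C=C(C)C)[C@H](C(C)=C)C(=O)Cl | intermediate (not isolated)
11 | (2S,3R,6S)-3-ethenyl-3-methyl-2,6-di(prop-1-en-2-yl)cyclohex-4-en-1-one (elema-1,3,8,11(13)-tetraen-6-one) | C=C[C@]1(C)C=C[C@@H](C(C)=C)C(=O)[C@H]1C(C)=C | intermediate
12 | (1R,2S,3R,6S)-3-ethenyl-3-methyl-2,6-di(prop-1-en-2-yl)cyclohex-4-en-1-ol (6β-OH, cis to both isopropenyls and to the C10 methyl) | C=C[C@]1(C)C=C[C@@H](C(C)=C)[C@@H](O)[C@H]1C(C)=C | intermediate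
13 | angelic acid, (2Z)-2-methylbut-2-enoic acid | C/C=C(/C)C(=O)O | starting material
14 | (2Z)-2-methylbut-2-enoic 2,4,6-trichlorobenzoic anhydride | C/C=C(/C)C(=O)OC(=O)c1c(Cl)cc(Cl)cc1Cl | intermediate (not isolated)
15 | (1R,2S,3R,6S)-3-ethenyl-3-methyl-2,6-di(prop-1-en-2-yl)cyclohex-4-en-1-yl (2Z)-2-methylbut-2-enoate | C=C[C@]1(C)C=C[C@@H](C(C)=C)[C@@H](OC(=O)/C(C)=C\C)[C@H]1C(C)=C | intermediate
16 | 12,15-diol of 15 (both prop-1-en-2-yl groups now 3-hydroxyprop-1-en-2-yl) | C=C[C@]1(C)C=C[C@@H](C(=C)CO)[C@@H](OC(=O)/C(C)=C\C)[C@H]1C(=C)CO | intermediate (not isolated)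
17 | 6β-angeloyloxy-elema-1,3,8,11(13)-tetraene-12,15-dial | C=C[C@]1(C)C=C[C@@H](C(=C)C=O)[C@@H](OC(=O)/C(C)=C\C)[C@H]1C(=C)C=O | intermediate
18 | 6β-angeloyloxy-8α,9α-dihydroxy-elema-1,3,11(13)-triene-12,15-dial | C=C[C@]1(C)[C@H](O)[C@H](O)[C@@H](C(=C)C=O)[C@@H](OC(=O)/C(C)=C\C)[C@H]1C(=C)C=O | intermediate (not isolated)
19 | 12,8α-lactol of 18 (γ-hemiacetal, both C12 epimers), 9α-OH and 15-al free | C=C[C@]1(C)[C@H](O)[C@@H]2OC(O)C(=C)[C@H]2[C@@H](OC(=O)/C(C)=C\C)[C@H]1C(=C)C=O | intermediate (not isolated)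
20 | 6β-angeloyloxy-9α-hydroxy-elema-1,3,11(13)-trien-15-al-12,8α-olide | C=C[C@]1(C)[C@H](O)[C@@H]2OC(=O)C(=C)[C@H]2[C@@H](OC(=O)/C(C)=C\C)[C@H]1C(=C)C=O | intermediate
21 | CNP0228039.1, (3aS,4S,5R,6S,7S,7aR)-7-acetoxy-6-ethenyl-6-methyl-3-methylidene-2-oxo-5-(3-oxoprop-1-en-2-yl)octahydro-1-benzofuran-4-yl (2Z)-2-methylbut-2-enoate | C=C[C@]1(C)[C@H](OC(C)=O)[C@@H]2OC(=O)C(=C)[C@H]2[C@@H](OC(=O)/C(C)=C\C)[C@H]1C(=C)C=O | target

## Step count and risks

Total steps: 10. Longest linear sequence: 10 (from 1; compounds 2, 4 and 13 are bought).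

**Step 5 (acyl–ene closure at the inner carbon of a conjugated diene).** The acylium may react elsewhere on the diene, or the triply activated C7–H of ketone 11 may allow conjugation. The fallback sets out from acid 9 and uses the milder aldehyde electrophile. LiAlH4 (Et2O, 0 °C) gives the primary alcohol F1, and Dess–Martin periodinane gives the aldehyde F2. A Me2AlCl-promoted type-I carbonyl–ene reaction (CH2Cl2, −78 °C, as for citronellal to isopulegol) then closes the ring to the 6α-alcohol F3. Buffered Dess–Martin oxidation of F3 comes back to the route at ketone 11, which is reduced at once as in step 6.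

**Step 8 (double SeO2 oxidation).** The doubly allylic C7–H may be attacked, or selenium species may isomerise the angelate. The fallback sets out from angelate 15 and replaces the selenium ene chemistry by an ene-type chlorination. Ca(OCl)2 with solid CO2 in CH2Cl2–H2O at 0 °C gives the bis(allylic chloride) F4. N-oxide oxidation of the two allylic chlorides (NMO, MeCN, rt) comes back to the route at bis-enal 17.

**Step 9 (proposed new tandem).** The Os and Cu/nitroxyl systems may interfere, or the lactol may not be oxidised cleanly next to the free diol equilibrium. The fallback sets out from bis-enal 17 and uses only known, separate reactions. Dihydroxylation under anhydrous boronate-trapping conditions (OsO4 cat., NMO, PhB(OH)2, CH2Cl2) gives the cyclic 8α,9α-phenylboronate F5, which is purified. Exchange with diethanolamine frees the diol, which is isolated as lactol 19. Oxidation of this allylic lactol with MnO2 (or Ag2CO3 on Celite) comes back to the route at hydroxy lactone 20.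

## Further compounds

F1 | step 5 | (2S,3R,4Z)-3-ethenyl-3,7-dimethyl-2-(prop-1-en-2-yl)octa-4,6-dien-1-ol | C=C[C@](C)(/C=C\C=C(C)C)[C@H](C(C)=C)CO
F2 | step 5 | (2S,3R,4Z)-3-ethenyl-3,7-dimethyl-2-(prop-1-en-2-yl)octa-4,6-dienal | C=C[C@](C)(/C=C\C=C(C)C)[C@H](C(C)=C)C=O
F3 | step 5 | (1S,2S,3R,6S)-3-ethenyl-3-methyl-2,6-di(prop-1-en-2-yl)cyclohex-4-en-1-ol (6α-epimer of 12) | C=C[C@]1(C)C=C[C@@H](C(C)=C)[C@H](O)[C@H]1C(C)=C
F4 | step 8 | 12,15-dichloride of 15 (both prop-1-en-2-yl groups now 3-chloroprop-1-en-2-yl) | C=C[C@]1(C)C=C[C@@H](C(=C)CCl)[C@@H](OC(=O)/C(C)=C\C)[C@H]1C(=C)CCl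
F5 | step 9 | cyclic 8α,9α-phenylboronate of diol 18 | C=C[C@]1(C)[C@@H]2OB(c3ccccc3)O[C@@H]2[C@@H](C(=C)C=O)[C@@H](OC(=O)/C(C)=C\C)[C@H]1C(=C)C=O
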